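**Plan**
- Retrosynthesis first opens both rings C at O1–C2 and C4–C4a (and at O1''–C2'' and C4''–C4a''), which leaves a biaryl bis-phenol and two 3-(4-methoxyphenyl)propiolate units.
- Ring A of the flavone joined through C8'' (double-primed numbers) is then cut at C8''–C8a'', C6''–C7'' and C4a''–C8a''. C8'' carries the aryl group between the oxygens on C8a'' and C7'', with a third oxygen on C5'': this is the 2-aryl-3-siloxy-5-alkoxyphenol pattern that a cyclobutenone/siloxyalkyne benzannulation delivers.
- Forward: ring A of the C6-linked flavone is a purchased benzene ring, converted in four steps into an aryl siloxyalkyne. The benzannulation builds ring A'' and with it the C6–C8'' biaryl bond. Both rings C then close together (deallylation, double oxa-Michael addition, saponification, double Friedel–Crafts acylation), and desilylation and BCl3 dealkylation finish the synthesis.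
- Stereochemistry: the target has no stereocentre, and the hindered biaryl axis is formed without control.

Key step: step 5

Remark: the target is drawn without an axial descriptor, so the C6–C8'' axis is taken as racemic; it becomes stereogenic only in step 9.

**Route**

Step 1
Reactants: 1 3,5-bis(benzyloxy)phenol
Product: 3 2,6-bis(benzyloxy)-4-hydroxybenzaldehyde, via iminium chloride 2 (not isolated)
Conditions: POCl3, DMF, MeCN, 0 °C to rt; then H2O
Reagents that add atoms: N,N-dimethylformamide CN(C)C=O; water O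
Why: Vilsmeier–Haack formylation of a 3,5-dialkoxyphenol goes mainly para to the free hydroxyl, at the carbon between the two ethers, as in the standard preparation of 4-hydroxy-2,6-dimethoxybenzaldehyde, and the minor ortho-formyl isomer should be removable by chromatography.

Step 2
Reactants: 3 2,6-bis(benzyloxy)-4-hydroxybenzaldehyde
Product: 4 4-(allyloxy)-2,6-bis(benzyloxy)benzaldehyde
Conditions: allyl bromide, K2CO3, DMF, rt
Reagents that add atoms: allyl bromide C=CCBr
Why: Williamson etherification of the single, acidic para-formyl phenol should be clean and installs the one ether that can later be removed without touching benzyl, ethyl or silyl groups.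

Step 3
Reactants: 4 4-(allyloxy)-2,6-bis(benzyloxy)benzaldehyde
Product: 5 5-(allyloxy)-1,3-bis(benzyloxy)-2-ethynylbenzene
Conditions: dimethyl (1-diazo-2-oxopropyl)phosphonate, K2CO3, MeOH/THF, rt
Reagents that add atoms: dimethyl (1-diazo-2-oxopropyl)phosphonate COP(=O)(OC)C(=[N+]=[N-])C(C)=O
Why: Seyferth–Gilbert homologation in its Ohira–Bestmann form converts aryl aldehydes into terminal alkynes under mild carbonate conditions that leave allyl and benzyl ethers alone.

Step 4
Reactants: 5 5-(allyloxy)-1,3-bis(benzyloxy)-2-ethynylbenzene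
Product: 8 {[4-(allyloxy)-2,6-bis(benzyloxy)phenyl]ethynyloxy}triisopropylsilane, via lithium acetylide 6 (not isolated), via lithium ynolate 7 (not isolated)
Conditions: LiN(SiMe3)2, THF, −78 °C; LiOOtBu (from t-BuOOH and LiN(SiMe3)2), −78 to 0 °C; iPr3SiOTf, −78 °C
Reagents that add atoms: tert-butyl hydroperoxide CC(C)(C)OO; triisopropylsilyl trifluoromethanesulfonate CC(C)[Si](OS(=O)(=O)C(F)(F)F)(C(C)C)C(C)C
Why: Oxygen transfer from lithium tert-butyl peroxide to a lithium acetylide followed by O-silylation of the ynolate with a bulky silyl triflate is the established one-flask route from terminal alkynes to triisopropylsiloxyalkynes, and the amide base avoids Wittig rearrangement of the benzyl ethers.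

Step 5
Reactants: 8 {[4-(allyloxy)-2,6-bis(benzyloxy)phenyl]ethynyloxy}triisopropylsilane; 9 3-ethoxycyclobut-2-en-1-one
Product: 14 4'-(allyloxy)-2',6'-bis(benzyloxy)-4-ethoxy-6-(triisopropylsilyloxy)biphenyl-2-ol, via vinylketene 10 (not isolated), via vinylcyclobutenone 11 (not isolated), via dienylketene 12 (not isolated), via cyclohexadienone 13 (not isolated)
Conditions: 9 (1.5 equiv), toluene, 110 °C, sealed tube
Reagents that add atoms: none
Why: Thermal 4π electrocyclic opening of 9 gives the 3-ethoxy vinylketene 10, and the aryl-bearing, nucleophilic carbon of siloxyalkyne 8 bonds to its ketene carbonyl carbon while the siloxy carbon bonds to the ketene α-carbon in a [2+2] cycloaddition (new bonds C8''–C8a'' and C6''–C7'') to give 11. A second 4π opening gives dienylketene 12, which closes ring A'' by 6π electrocyclisation (remaking C4a''–C8a'') to 13, and 13 tautomerises to the phenol. This is the Danheiser benzannulation of cyclobutenones with siloxyalkynes, which gives 2-substituted resorcinol monosilyl ethers and for which 3-oxygenated cyclobutenones are established vinylketene sources. No stereocentre is formed in the product, and the axis is not yet stereogenic because the benzyloxy-bearing ring is symmetric. The step needs the head-to-tail orientation of ketene and alkyne, which the oxygen directly on the alkyne secures by polarising it more strongly than the aryl group, so that the free hydroxyl (the later O1'') and the siloxy group flank the aryl-bearing carbon. At 110 °C the allyl aryl ether should stay below the onset of Claisen rearrangement, and the hindered product phenol should be a poor trap for the ketene.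

Step 6
Reactants: 14 4'-(allyloxy)-2',6'-bis(benzyloxy)-4-ethoxy-6-(triisopropylsilyloxy)biphenyl-2-ol
Product: 15 2',6'-bis(benzyloxy)-4-ethoxy-6-(triisopropylsilyloxy)biphenyl-2,4'-diol
Conditions: Pd(PPh3)4 (5 mol %), morpholine, THF, rt
Reagents that add atoms: none
Why: Zerovalent palladium ionises the allyl aryl ether to a π-allyl complex that morpholine captures (Tsuji–Trost deallylation), which frees the second phenol without affecting benzyl, ethyl or silyl ethers.

Step 7
Reactants: 15 2',6'-bis(benzyloxy)-4-ethoxy-6-(triisopropylsilyloxy)biphenyl-2,4'-diol; 16 methyl 3-(4-methoxyphenyl)propiolate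
Product: 17 dimethyl (2Z,2'Z)-3,3'-{[2',6'-bis(benzyloxy)-4-ethoxy-6-(triisopropylsilyloxy)biphenyl-2,4'-diyl]bis(oxy)}bis[3-(4-methoxyphenyl)prop-2-enoate]
Conditions: 16 (2.5 equiv), K2CO3 (0.3 equiv), dry DMF, 70 °C
Reagents that add atoms: none
Why: Base-catalysed oxa-Michael addition of phenoxides to the β-carbon of arylpropiolates is the first stage of the Ruhemann-type flavone synthesis; anti addition should give mainly the Z ethers, and either geometry can be carried on because acid equilibrates the push–pull alkene in step 9.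

Step 8
Reactants: 17 the bis(aryloxycinnamate) dimethyl ester
Product: 18 (2Z,2'Z)-3,3'-{[2',6'-bis(benzyloxy)-4-ethoxy-6-(triisopropylsilyloxy)biphenyl-2,4'-diyl]bis(oxy)}bis[3-(4-methoxyphenyl)prop-2-enoic acid]
Conditions: LiOH, THF/MeOH/H2O, rt; then 1 M HCl to pH 3
Reagents that add atoms: lithium hydroxide [Li+].[OH-]
Why: Saponification of the methyl esters is routine, and at room temperature hydroxide is expected to attack the ester carbonyl in preference to the β-carbon and to spare the hindered aryl triisopropylsilyl ether.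

Step 9
Reactants: 18 the bis(aryloxycinnamic acid)
Product: 20 5,7-bis(benzyloxy)-6-[5-ethoxy-2-(4-methoxyphenyl)-4-oxo-7-(triisopropylsilyloxy)-4H-chromen-8-yl]-2-(4-methoxyphenyl)-4H-chromen-4-one, via mixed anhydride 19 (not isolated)
Conditions: (CF3CO)2O, CH2Cl2, 0 °C to rt; then aqueous NaHCO3
Reagents that add atoms: none
Why: Intramolecular Friedel–Crafts acylation through the trifluoroacetic mixed anhydride, the mild way xanthones are closed from 2-aryloxybenzoic acids, should acylate each trioxygenated ring at the ortho carbon within reach (C4a and C4a'') and close both rings C without the strong acid that would strip benzyl or silyl groups; the axis becomes stereogenic here and forms as the racemate.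

Step 10
Reactants: 20 the benzyl-, ethyl- and silyl-protected biflavone
Product: 21 5,7-bis(benzyloxy)-6-[5-ethoxy-7-hydroxy-2-(4-methoxyphenyl)-4-oxo-4H-chromen-8-yl]-2-(4-methoxyphenyl)-4H-chromen-4-one
Conditions: Bu4NF, THF, 0 °C; then aqueous NH4Cl
Reagents that add atoms: none
Why: Fluoride cleavage of the aryl silyl ether should be fast for a 7-siloxyflavone, whose phenoxide is a vinylogous carboxylate and a good leaving group on silicon.

Step 11
Reactants: 21 the 7''-hydroxy biflavone
Product: 22 5,7-dihydroxy-6-[5,7-dihydroxy-2-(4-methoxyphenyl)-4-oxo-4H-chromen-8-yl]-2-(4-methoxyphenyl)-4H-chromen-4-one (CNP0226117.0)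
Conditions: BCl3 (excess), C6HMe5, CH2Cl2, −78 °C to rt; then MeOH, aqueous HCl
Reagents that add atoms: none
Why: BCl3 with pentamethylbenzene as benzyl-cation trap cleaves aryl benzyl ethers at low temperature, and on warming the boron chelate between the C4'' carbonyl and the peri oxygen delivers chloride to the ethyl group (chelation-assisted dealkylation of 5-alkoxyflavones), while the unchelated 4'-methyl ethers should remain.

**Compound list**

1 | 3,5-bis(benzyloxy)phenol | Oc1cc(OCc2ccccc2)cc(OCc2ccccc2)c1 | starting material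
2 | N-{[2,6-bis(benzyloxy)-4-hydroxyphenyl]methylidene}-N-methylmethanaminium chloride | C[N+](C)=Cc1c(OCc2ccccc2)cc(O)cc1OCc1ccccc1.[Cl-] | intermediate
3 | 2,6-bis(benzyloxy)-4-hydroxybenzaldehyde | O=Cc1c(OCc2ccccc2)cc(O)cc1OCc1ccccc1 | intermediate
4 | 4-(allyloxy)-2,6-bis(benzyloxy)benzaldehyde | C=CCOc1cc(OCc2ccccc2)c(C=O)c(OCc2ccccc2)c1 | intermediate
5 | 5-(allyloxy)-1,3-bis(benzyloxy)-2-ethynylbenzene | C=CCOc1cc(OCc2ccccc2)c(C#C)c(OCc2ccccc2)c1 | intermediate
6 | lithium [4-(allyloxy)-2,6-bis(benzyloxy)phenyl]acetylide | [Li]C#Cc1c(OCc2ccccc2)cc(OCC=C)cc1OCc1ccccc1 | intermediate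
7 | lithium 2-[4-(allyloxy)-2,6-bis(benzyloxy)phenyl]ethynolate | [Li]OC#Cc1c(OCc2ccccc2)cc(OCC=C)cc1OCc1ccccc1 | intermediate
8 | {[4-(allyloxy)-2,6-bis(benzyloxy)phenyl]ethynyloxy}triisopropylsilane | C=CCOc1cc(OCc2ccccc2)c(C#CO[Si](C(C)C)(C(C)C)C(C)C)c(OCc2ccccc2)c1 | intermediate
9 | 3-ethoxycyclobut-2-en-1-one | CCOC1=CC(=O)C1 | starting material
10 | 3-ethoxybuta-1,3-dien-1-one (vinylketene) | CCOC(=C)C=C=O | intermediate
11 | 2-[4-(allyloxy)-2,6-bis(benzyloxy)phenyl]-4-(1-ethoxyvinyl)-3-(triisopropylsilyloxy)cyclobut-2-en-1-one (racemic) | CCOC(=C)C1C(=O)C(c2c(OCc3ccccc3)cc(OCC=C)cc2OCc2ccccc2)=C1O[Si](C(C)C)(C(C)C)C(C)C | intermediate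
12 | (3E)-2-[4-(allyloxy)-2,6-bis(benzyloxy)phenyl]-5-ethoxy-3-(triisopropylsilyloxy)hexa-1,3,5-trien-1-one (ketene and ethoxyvinyl groups cis) | CCOC(=C)/C=C(O[Si](C(C)C)(C(C)C)C(C)C)\C(=C=O)c1c(OCc2ccccc2)cc(OCC=C)cc1OCc1ccccc1 | intermediate
13 | 2-[4-(allyloxy)-2,6-bis(benzyloxy)phenyl]-5-ethoxy-3-(triisopropylsilyloxy)cyclohexa-2,4-dien-1-one | CCOC1=CC(O[Si](C(C)C)(C(C)C)C(C)C)=C(c2c(OCc3ccccc3)cc(OCC=C)cc2OCc2ccccc2)C(=O)C1 | intermediate
14 | 4'-(allyloxy)-2',6'-bis(benzyloxy)-4-ethoxy-6-(triisopropylsilyloxy)biphenyl-2-ol | CCOc1cc(O)c(-c2c(OCc3ccccc3)cc(OCC=C)cc2OCc2ccccc2)c(O[Si](C(C)C)(C(C)C)C(C)C)c1 | intermediate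
15 | 2',6'-bis(benzyloxy)-4-ethoxy-6-(triisopropylsilyloxy)biphenyl-2,4'-diol | CCOc1cc(O)c(-c2c(OCc3ccccc3)cc(O)cc2OCc2ccccc2)c(O[Si](C(C)C)(C(C)C)C(C)C)c1 | intermediate
16 | methyl 3-(4-methoxyphenyl)propiolate | COC(=O)C#Cc1ccc(OC)cc1 | starting material
17 | dimethyl (2Z,2'Z)-3,3'-{[2',6'-bis(benzyloxy)-4-ethoxy-6-(triisopropylsilyloxy)biphenyl-2,4'-diyl]bis(oxy)}bis[3-(4-methoxyphenyl)prop-2-enoate] | CCOc1cc(O/C(=C\C(=O)OC)c2ccc(OC)cc2)c(-c2c(OCc3ccccc3)cc(O/C(=C\C(=O)OC)c3ccc(OC)cc3)cc2OCc2ccccc2)c(O[Si](C(C)C)(C(C)C)C(C)C)c1 | intermediate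
18 | (2Z,2'Z)-3,3'-{[2',6'-bis(benzyloxy)-4-ethoxy-6-(triisopropylsilyloxy)biphenyl-2,4'-diyl]bis(oxy)}bis[3-(4-methoxyphenyl)prop-2-enoic acid] | CCOc1cc(O/C(=C\C(=O)O)c2ccc(OC)cc2)c(-c2c(OCc3ccccc3)cc(O/C(=C\C(=O)O)c3ccc(OC)cc3)cc2OCc2ccccc2)c(O[Si](C(C)C)(C(C)C)C(C)C)c1 | intermediate
19 | bis(trifluoroacetic) mixed anhydride of diacid 18 | CCOc1cc(O/C(=C\C(=O)OC(=O)C(F)(F)F)c2ccc(OC)cc2)c(-c2c(OCc3ccccc3)cc(O/C(=C\C(=O)OC(=O)C(F)(F)F)c3ccc(OC)cc3)cc2OCc2ccccc2)c(O[Si](C(C)C)(C(C)C)C(C)C)c1 | intermediate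
20 | 5,7-bis(benzyloxy)-6-[5-ethoxy-2-(4-methoxyphenyl)-4-oxo-7-(triisopropylsilyloxy)-4H-chromen-8-yl]-2-(4-methoxyphenyl)-4H-chromen-4-one (racemic axis) | COc1ccc(-c2cc(=O)c3c(OCc4ccccc4)c(-c4c(O[Si](C(C)C)(C(C)C)C(C)C)cc(OCC)c5c(=O)cc(-c6ccc(OC)cc6)oc45)c(OCc4ccccc4)cc3o2)cc1 | intermediate
21 | 5,7-bis(benzyloxy)-6-[5-ethoxy-7-hydroxy-2-(4-methoxyphenyl)-4-oxo-4H-chromen-8-yl]-2-(4-methoxyphenyl)-4H-chromen-4-one (racemic axis) | COc1ccc(-c2cc(=O)c3c(OCc4ccccc4)c(-c4c(O)cc(OCC)c5c(=O)cc(-c6ccc(OC)cc6)oc45)c(OCc4ccccc4)cc3o2)cc1 | intermediate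
22 | 5,7-dihydroxy-6-[5,7-dihydroxy-2-(4-methoxyphenyl)-4-oxo-4H-chromen-8-yl]-2-(4-methoxyphenyl)-4H-chromen-4-one (racemic axis) | COc1ccc(-c2cc(=O)c3c(O)c(-c4c(O)cc(O)c5c(=O)cc(-c6ccc(OC)cc6)oc45)c(O)cc3o2)cc1 | target

**Summary**

Total step count: 11. Longest linear sequence: 11 steps (1 to 22); 9 and 16 are purchased and enter at steps 5 and 7.

Steps most likely to fail:

Step 5. The donor-stabilised cyclobutenone 9 may open too slowly, so that at the temperature required the siloxyalkyne is lost to desilylation or oligomerisation, or the allyl ether begins to rearrange. The fallback sets out from 8 and comes back at 14, and generates the same vinylketene 10 at room temperature by photochemical Wolff rearrangement (the diazo ketone variant of the same benzannulation). Ethyl vinyl ether would be lithiated with t-BuLi to 1-ethoxyvinyllithium F1, which is acylated with N-methoxy-N-methylacetamide to 3-ethoxybut-3-en-2-one F2. Trifluoroacetylation of its lithium enolate (LiN(SiMe3)2, CF3CO2CH2CF3, THF, −78 °C) should give 5-ethoxy-1,1,1-trifluorohex-5-ene-2,4-dione F3, and detrifluoroacetylative diazo transfer (MsN3, Et3N, H2O, MeCN) should give 1-diazo-3-ethoxybut-3-en-2-one F4. Irradiation of F4 with 8 (CH2Cl2, 300 nm, rt) should lead through 10 to 11, and brief warming in toluene at 80 °C should complete the passage through 12 and 13 to 14.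

Step 7. Conjugate addition of the phenoxide beside the biaryl axis to the donor-deactivated propiolate may be sluggish, and prolonged heating with carbonate may strip the silyl ether and expose a third phenol to addition. The fallback sets out from 15 and 16 and comes back at 17, and replaces conjugate addition to the alkyne by addition–elimination on a vinyl chloride. Hydrochlorination of 16 (LiCl, AcOH, MeCN, 80 °C) should give methyl (Z)-3-chloro-3-(4-methoxyphenyl)prop-2-enoate F5. Both phenoxides of 15 would then displace chloride from F5 (K2CO3, catalytic DABCO, MeCN, rt) to give 17 without heating.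

Step 9. Ionisation of the donor-stabilised mixed anhydride may stall, or the acid set free may transfer benzyl groups onto the electron-rich rings. The fallback sets out from 18 and comes back at 20, and closes both rings by amide activation (a Vilsmeier–Haack-type acylation) under pyridine-buffered conditions. Coupling of 18 with dimethylamine (EDC·HCl, HOBt, CH2Cl2) should give (2Z,2'Z)-3,3'-{[2',6'-bis(benzyloxy)-4-ethoxy-6-(triisopropylsilyloxy)biphenyl-2,4'-diyl]bis(oxy)}bis[3-(4-methoxyphenyl)-N,N-dimethylprop-2-enamide] F6. Treatment with Tf2O and 2-chloropyridine (CH2Cl2, −78 to 0 °C) should cyclise it to the 4,4''-bis(dimethyliminium) bis(triflate) analogue of 20 F7, which aqueous NaHCO3 hydrolyses to 20.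

**Further compounds**

F1 | step 5 | 1-ethoxyvinyllithium | [Li]C(=C)OCC
F2 | step 5 | 3-ethoxybut-3-en-2-one | CCOC(=C)C(C)=O
F3 | step 5 | 5-ethoxy-1,1,1-trifluorohex-5-ene-2,4-dione | CCOC(=C)C(=O)CC(=O)C(F)(F)F
F4 | step 5 | 1-diazo-3-ethoxybut-3-en-2-one | CCOC(=C)C(=O)C=[N+]=[N-]
F5 | step 7 | methyl (Z)-3-chloro-3-(4-methoxyphenyl)prop-2-enoate | COC(=O)/C=C(\Cl)c1ccc(OC)cc1
F6 | step 9 | (2Z,2'Z)-3,3'-{[2',6'-bis(benzyloxy)-4-ethoxy-6-(triisopropylsilyloxy)biphenyl-2,4'-diyl]bis(oxy)}bis[3-(4-methoxyphenyl)-N,N-dimethylprop-2-enamide] | CCOc1cc(O/C(=C\C(=O)N(C)C)c2ccc(OC)cc2)c(-c2c(OCc3ccccc3)cc(O/C(=C\C(=O)N(C)C)c3ccc(OC)cc3)cc2OCc2ccccc2)c(O[Si](C(C)C)(C(C)C)C(C)C)c1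
F7 | step 9 | 4,4''-bis(dimethyliminium) bis(trifluoromethanesulfonate) analogue of 20 (not isolated) | COc1ccc(-c2cc(=[N+](C)C)c3c(OCc4ccccc4)c(-c4c(O[Si](C(C)C)(C(C)C)C(C)C)cc(OCC)c5c(=[N+](C)C)cc(-c6ccc(OC)cc6)oc45)c(OCc4ccccc4)cc3o2)cc1.[O-]S(=O)(=O)C(F)(F)F.[O-]S(=O)(=O)C(F)(F)F
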